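Both halves of the target are (S)-herbertenediol: a benzene ring carrying hydroxyls at C1 and C2, the quaternary cyclopentane carbon at C3 and a methyl at C5. That quaternary carbon is C1 of (1S,3R)-camphoric acid and is never touched; its carboxyl carbon is carried forward to become the cyclopentane-bound alkyne carbon of ynal 12. The key step exploits this by growing the whole benzene ring on that carbon: thermal [4+2] benzannulation of 12 with vinylketene acetal 15 gives salicylaldehyde 17 with OH, CHO, cyclopentyl and methyl in place. Dakin oxidation then gives the catechol, whose ortho-quinone, through its para-quinone methide tautomer, alkylates C6 of a second catechol molecule.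

Key step: step 9

Assumptions and remarks on the chemistry:
- Catechol numbering throughout is that of herbertenediol: OH on C1 and C2, cyclopentyl on C3, methyl on C5, free CH at C4 and C6.
- (1S,3R)-(−)-camphoric acid is taken as a purchasable enantiomer; the commoner (1R,3S)-(+)-acid would lead to the mirror-image target.
- Dibromoalkene 9 carries the descriptor R only because the CIP priorities change; the spatial arrangement at the quaternary carbon is the same in every compound.
- Partial epimerisation at the CH(CO2H) carbon of acid 3 (C3 of camphoric acid) would not matter, because that centre is removed in step 3.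

Step 1
Reactants: 1 (1S,3R)-(−)-camphoric acid
Product: 2 dimethyl (1S,3R)-1,2,2-trimethylcyclopentane-1,3-dicarboxylate
Conditions: MeI, K2CO3, DMF, rt
Reagents that add atoms: iodomethane, CI
Why: Carboxylate O-alkylation (SN2 esterification) does not need access to the hindered C1 carbonyl carbon, so both acids should be esterified without touching either stereocentre.

Step 2
Reactants: 2 dimethyl (1S,3R)-1,2,2-trimethylcyclopentane-1,3-dicarboxylate
Product: 3 (1R,3S)-3-(methoxycarbonyl)-2,2,3-trimethylcyclopentane-1-carboxylic acid
Conditions: KOH (1.1 equiv), MeOH–H2O, reflux; then 1 M HCl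
Reagents that add atoms: potassium hydroxide, [K+].[OH-]
Why: Saponification by acyl–oxygen cleavage should be far faster at the secondary C3 ester than at the tertiary C1 ester, which is flanked by two fully substituted carbons, a long-established selectivity of camphoric diesters.

Step 3
Reactants: 3 (1R,3S)-3-(methoxycarbonyl)-2,2,3-trimethylcyclopentane-1-carboxylic acid
Product: 6 methyl (S)-1,2,2-trimethylcyclopentane-1-carboxylate, via acid chloride 4 (not isolated), via Barton ester 5 (not isolated)
Conditions: (COCl)2, cat. N,N-dimethylformamide, CH2Cl2, 0 °C → rt; then sodium 2-thioxopyridin-1(2H)-olate, cat. 4-(dimethylamino)pyridine, t-BuSH, PhMe, hν (visible lamp), reflux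
Reagents that add atoms: none
Why: Barton reductive decarboxylation, in which light-induced fragmentation of thiohydroxamate ester 5 releases CO2 and the secondary ring radical at the former carboxyl-bearing carbon, which abstracts hydrogen from t-BuSH, while the inert tertiary ester and the quaternary stereocentre are untouched and the CH stereocentre disappears.

Step 4
Reactants: 6 methyl (S)-1,2,2-trimethylcyclopentane-1-carboxylate
Product: 7 [(S)-1,2,2-trimethylcyclopentyl]methanol
Conditions: LiAlH4, THF, 0 °C → reflux; then Na2SO4·10H2O
Reagents that add atoms: none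
Why: Hydride reduction with LiAlH4 should convert even this hindered ester into the primary neopentyl-type alcohol, and no bond at the stereocentre changes.

Step 5
Reactants: 7 [(S)-1,2,2-trimethylcyclopentyl]methanol
Product: 8 (S)-1,2,2-trimethylcyclopentane-1-carbaldehyde
Conditions: Dess–Martin periodinane, CH2Cl2, 0 °C → rt; washed and dried solution used directly (volatile product)
Reagents that add atoms: none
Why: Dess–Martin oxidation of a primary alcohol stops at the aldehyde, which has no α-hydrogen and therefore can neither enolise nor epimerise.

Step 6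
Reactants: 8 (S)-1,2,2-trimethylcyclopentane-1-carbaldehyde
Product: 9 (R)-1-(2,2-dibromoethenyl)-1,2,2-trimethylcyclopentane
Conditions: CBr4, PPh3, Zn dust, CH2Cl2, rt, 24 h; then 8, rt → 40 °C
Reagents that add atoms: carbon tetrabromide, BrC(Br)(Br)Br
Why: Corey–Fuchs dibromo-olefination (Wittig reaction of Ph3P=CBr2, preformed with Zn so that no acidic phosphorus bromide is present) is reliable for non-enolisable α-quaternary aldehydes of the pivalaldehyde type, and no bond at the stereocentre is touched.

Step 7
Reactants: 9 (R)-1-(2,2-dibromoethenyl)-1,2,2-trimethylcyclopentane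
Product: 12 3-[(S)-1,2,2-trimethylcyclopentyl]prop-2-ynal, via lithium acetylide 10 (not isolated), via lithium hemiaminal alkoxide 11 (not isolated)
Conditions: n-BuLi (2.1 equiv), THF, −78 → 0 °C; DMF, −78 → 0 °C; inverse quench into cold 10% aq KH2PO4/MTBE
Reagents that add atoms: N,N-dimethylformamide, CN(C)C=O
Why: Second half of the Corey–Fuchs sequence, in which Br/Li exchange, Fritsch–Buttenberg–Wiechell 1,2-hydrogen shift and deprotonation give acetylide 10, whose addition to DMF gives the stable hemiaminal salt 11 that releases the ynal only on inverse buffered quench, so that liberated Me2NH cannot add to the triple bond.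

Step 8
Reactants: 13 methyl 3-methylbut-2-enoate
Product: 15 1-methoxy-3-methyl-1-(trimethylsilyloxy)buta-1,3-diene, via lithium dienolate 14 (not isolated)
Conditions: LiN(i-Pr)2, THF, −78 °C; Me3SiCl, −78 °C → rt; pentane, filtration, distillation
Reagents that add atoms: chlorotrimethylsilane, C[Si](C)(C)Cl
Why: Kinetic γ-deprotonation of the senecioate ester gives the cross-conjugated dienolate 14, which the hard silyl chloride traps on oxygen to give the known, distillable vinylketene acetal (enolate O-silylation).

Step 9
Reactants: 12 3-[(S)-1,2,2-trimethylcyclopentyl]prop-2-ynal; 15 1-methoxy-3-methyl-1-(trimethylsilyloxy)buta-1,3-diene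
Product: 17 2-hydroxy-4-methyl-6-[(S)-1,2,2-trimethylcyclopentyl]benzaldehyde, via cycloadduct ketal 16 (not isolated)
Conditions: 15 (2 equiv), PhMe, 80 → 110 °C, sealed tube, Ar; then 1 M HCl, THF, 0 °C → rt
Reagents that add atoms: none
Why: Diene 15, made electron-rich by its two terminal oxygens, and the electron-poor ynal 12 should react on heating in a normal-demand, markedly asynchronous Diels–Alder cycloaddition in which the CH2 end of the diene bonds first to the alkyne carbon carrying the cyclopentyl group and the ketene acetal carbon then bonds to the formyl-bearing alkyne carbon, giving cyclohexa-1,4-diene ketal 16, which on acid work-up loses Me3SiOH and MeOH through the cross-conjugated dienone and tautomerises to the phenol. The closest known reaction type is the benzannulation of acetylenic esters, ketones and aldehydes with 1-alkoxy-1-silyloxybuta-1,3-dienes to salicylate-type arenes. The single ring closed, the six-membered carbocycle, is formed by intermolecular [4+2] cycloaddition and then aromatised by elimination. No lasting stereocentre is created (the ketal carbon of 16 is lost) and the quaternary centre is a spectator with no enolisable or ionisable bond. The step needs ortho regioselectivity and C≡C over C=O chemoselectivity: the first follows from the match of the largest HOMO coefficient at the diene CH2 with the largest LUMO coefficient at the ynal β-carbon, the second from the absence of any Lewis acid, which keeps Mukaiyama-type and hetero-Diels–Alder attack on the formyl group slow. The linear alkyne holds the bulky quaternary carbon away from the two forming bonds, which is why a cycloaddition is chosen for this crowded position.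

Step 10
Reactants: 17 2-hydroxy-4-methyl-6-[(S)-1,2,2-trimethylcyclopentyl]benzaldehyde
Product: 19 (S)-herbertenediol [5-methyl-3-[(S)-1,2,2-trimethylcyclopentyl]benzene-1,2-diol], via aryl formate 18 (not isolated)
Conditions: 30% H2O2, B(OH)3, cat. H2SO4, THF, rt, Ar; then reductive aqueous work-up
Reagents that add atoms: hydrogen peroxide, OO
Why: Dakin oxidation in its acidic borate variant, in which H2O2 adds to the formyl group, the electron-rich aryl group (ortho OH, para CH3) migrates to oxygen in Baeyer–Villiger fashion to give formate 18, and this is hydrolysed in the aqueous acid, while borate complexation and the acidic medium protect the oxidation-prone catechol.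

Step 11
Reactants: 19 (S)-herbertenediol
Product: 20 5-methyl-3-[(S)-1,2,2-trimethylcyclopentyl]cyclohexa-3,5-diene-1,2-dione
Conditions: Ag2O, Na2SO4, Et2O, 0 °C, dark; filtration through Celite, cold concentration, used the same day (only the portion of 19 needed as electrophile is oxidised)
Reagents that add atoms: none
Why: Two-electron dehydrogenation of a catechol to its ortho-quinone with Ag2O in dry ether is the classical preparation of such quinones, the tert-alkyl group at C3 should retard self-condensation, and no bond at the stereocentre is involved.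

Step 12
Reactants: 19 (S)-herbertenediol; 20 5-methyl-3-[(S)-1,2,2-trimethylcyclopentyl]cyclohexa-3,5-diene-1,2-dione
Product: 22 3-{[3,4-dihydroxy-5-[(S)-1,2,2-trimethylcyclopentyl]phenyl]methyl}-4-methyl-6-[(S)-1,2,2-trimethylcyclopentyl]benzene-1,2-diol (target CNP0137546.1), via para-quinone methide 21 (not isolated)
Conditions: 19 in threefold excess, Et3N (0.2 equiv), degassed CH2Cl2, 0 °C, Ar; 20 in CH2Cl2 added slowly, then rt; aq Na2S2O4 quench; unreacted 19 recovered by chromatography
Reagents that add atoms: none
Why: Base-catalysed vinylogous enolisation of the 4-alkyl-ortho-quinone moves a proton from the C5 methyl to the oxygen on C1 (meta to it) and leaves the C2 carbonyl para to the new methylidene, giving para-quinone methide 21, which C6 of catechol 19 (C4 being shielded by the quaternary carbon) should trap in a Friedel–Crafts-type 1,6-conjugate addition that rearomatises both rings, while slow addition of 20 limits direct quinone–catechol coupling, redox exchange between 19 and 20 only regenerates the same pair, and the dithionite quench returns any quinone-level material to the catechol level.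

Compound list
1 | (1S,3R)-(−)-camphoric acid, (1S,3R)-1,2,2-trimethylcyclopentane-1,3-dicarboxylic acid | OC(=O)[C@@]1(C)CC[C@@H](C(O)=O)C1(C)C | starting material
2 | dimethyl (1S,3R)-1,2,2-trimethylcyclopentane-1,3-dicarboxylate | COC(=O)[C@@]1(C)CC[C@@H](C(=O)OC)C1(C)C | intermediate
3 | (1R,3S)-3-(methoxycarbonyl)-2,2,3-trimethylcyclopentane-1-carboxylic acid | COC(=O)[C@@]1(C)CC[C@@H](C(O)=O)C1(C)C | intermediate
4 | methyl (1S,3R)-3-(chlorocarbonyl)-1,2,2-trimethylcyclopentane-1-carboxylate | COC(=O)[C@@]1(C)CC[C@@H](C(Cl)=O)C1(C)C | intermediate
5 | methyl (1S,3R)-1,2,2-trimethyl-3-{[(2-thioxopyridin-1(2H)-yl)oxy]carbonyl}cyclopentane-1-carboxylate | COC(=O)[C@@]1(C)CC[C@@H](C(=O)On2ccccc2=S)C1(C)C | intermediate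
6 | methyl (S)-1,2,2-trimethylcyclopentane-1-carboxylate | COC(=O)[C@@]1(C)CCCC1(C)C | intermediate
7 | [(S)-1,2,2-trimethylcyclopentyl]methanol | OC[C@@]1(C)CCCC1(C)C | intermediate
8 | (S)-1,2,2-trimethylcyclopentane-1-carbaldehyde | O=C[C@@]1(C)CCCC1(C)C | intermediate
9 | (R)-1-(2,2-dibromoethenyl)-1,2,2-trimethylcyclopentane | BrC(Br)=C[C@@]1(C)CCCC1(C)C | intermediate
10 | lithium 2-[(S)-1,2,2-trimethylcyclopentyl]ethyn-1-ide | [Li]C#C[C@@]1(C)CCCC1(C)C | intermediate
11 | lithium 1-(dimethylamino)-3-[(S)-1,2,2-trimethylcyclopentyl]prop-2-yn-1-olate | [Li]OC(N(C)C)C#C[C@@]1(C)CCCC1(C)C | intermediate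
12 | 3-[(S)-1,2,2-trimethylcyclopentyl]prop-2-ynal | O=CC#C[C@@]1(C)CCCC1(C)C | intermediate
13 | methyl 3-methylbut-2-enoate | COC(=O)C=C(C)C | starting material
14 | lithium 1-methoxy-3-methylbuta-1,3-dien-1-olate | COC(O[Li])=CC(C)=C | intermediate
15 | 1-methoxy-3-methyl-1-(trimethylsilyloxy)buta-1,3-diene | COC(O[Si](C)(C)C)=CC(C)=C | intermediate
16 | 6-methoxy-4-methyl-2-[(S)-1,2,2-trimethylcyclopentyl]-6-(trimethylsilyloxy)cyclohexa-1,4-diene-1-carbaldehyde | O=CC1=C([C@@]2(C)CCCC2(C)C)CC(C)=CC1(OC)O[Si](C)(C)C | intermediate
17 | 2-hydroxy-4-methyl-6-[(S)-1,2,2-trimethylcyclopentyl]benzaldehyde | O=Cc1c(O)cc(C)cc1[C@@]2(C)CCCC2(C)C | intermediate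
18 | 2-hydroxy-4-methyl-6-[(S)-1,2,2-trimethylcyclopentyl]phenyl formate | O=COc1c(O)cc(C)cc1[C@@]2(C)CCCC2(C)C | intermediate
19 | (S)-herbertenediol, 5-methyl-3-[(S)-1,2,2-trimethylcyclopentyl]benzene-1,2-diol | Cc1cc(O)c(O)c(c1)[C@@]2(C)CCCC2(C)C | intermediate
20 | 5-methyl-3-[(S)-1,2,2-trimethylcyclopentyl]cyclohexa-3,5-diene-1,2-dione | CC1=CC(=O)C(=O)C(=C1)[C@@]2(C)CCCC2(C)C | intermediate
21 | 2-hydroxy-4-methylidene-6-[(S)-1,2,2-trimethylcyclopentyl]cyclohexa-2,5-dien-1-one | C=C1C=C(O)C(=O)C(=C1)[C@@]2(C)CCCC2(C)C | intermediate
22 | 3-{[3,4-dihydroxy-5-[(S)-1,2,2-trimethylcyclopentyl]phenyl]methyl}-4-methyl-6-[(S)-1,2,2-trimethylcyclopentyl]benzene-1,2-diol (CNP0137546.1) | Cc1cc([C@@]2(C)CCCC2(C)C)c(O)c(O)c1Cc1cc(O)c(O)c([C@@]2(C)CCCC2(C)C)c1 | target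

Total step count: 12. Longest linear sequence: 11 steps (steps 1–7 and 9–12, from 1 to 22); step 8 is a one-step side branch.

Steps most likely to fail

Step 12. The quinone may partition away from the methyl-to-oxygen proton shift: direct attack of the catechol on the quinone ring (biaryl or diaryl ether coupling), semiquinone radical coupling, or further oxidation of the product by remaining quinone with oligomerisation may outrun benzylic trapping. The fallback avoids every quinone-level species. It sets out from 19, which is acetylated (Ac2O, pyridine) to herbertenediol diacetate F1. Wohl–Ziegler bromination (NBS, 2,2'-azobis(2-methylpropionitrile), PhCF3, reflux) should then give the benzylic bromide F2, because the two acetoxy groups deactivate the ring towards electrophilic bromination. Friedel–Crafts benzylation of a second portion of 19 at C6 with F2 (ZnCl2, 1,2-dichloroethane, 60 °C) should give the ring-B diacetate of the target F3. Acidic methanolysis (HCl, MeOH, Ar) of the two acetates returns to the route at 22.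

Step 9. Bond formation at the alkyne carbon next to the quaternary centre may be too slow, so that attack of the ketene acetal on the formyl group, desilylation of the diene or polymerisation of the ynal take over. The fallback moves the activation from the aldehyde to an ester, which has no competing electrophilic carbonyl and tolerates forcing. It sets out from 9, which is converted with n-BuLi through acetylide 10 and quenched with methyl chloroformate to the methyl ynoate F4. Diels–Alder reaction of F4 with diene 15 (neat, 130–150 °C, sealed tube), the best-precedented case of this benzannulation, should give the cycloadduct ester F5, which on acid work-up aromatises to the methyl salicylate F6. LiAlH4 reduction to the salicyl alcohol F7 and selective benzylic oxidation with MnO2 in CH2Cl2 return to the route at 17.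

Step 10. Peroxide addition to the doubly ortho-flanked formyl group may be slow, allowing over-oxidation of the electron-rich catechol product (quinone formation or ring cleavage) or hydride migration to the benzoic acid. The fallback keeps the oxygen functions masked during the oxidation. It sets out from 17, which is O-methylated (MeI, K2CO3, acetone) to the methyl ether aldehyde F8; this is also the compound step 9 would deliver if the cycloadduct lost silanol instead of methanol. Baeyer–Villiger oxidation with mCPBA in CH2Cl2 should give the guaiacol-type aryl formate F9. BBr3 (CH2Cl2, −78 °C → rt, aqueous work-up) then cleaves both the formate and the methyl ether and returns to the route at 19.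

Further compounds
F1 | step 12 | 5-methyl-3-[(S)-1,2,2-trimethylcyclopentyl]-1,2-phenylene diacetate | CC(=O)Oc1cc(C)cc([C@@]2(C)CCCC2(C)C)c1OC(C)=O
F2 | step 12 | 5-(bromomethyl)-3-[(S)-1,2,2-trimethylcyclopentyl]-1,2-phenylene diacetate | CC(=O)Oc1cc(CBr)cc([C@@]2(C)CCCC2(C)C)c1OC(C)=O
F3 | step 12 | 5-({2,3-dihydroxy-6-methyl-4-[(S)-1,2,2-trimethylcyclopentyl]phenyl}methyl)-3-[(S)-1,2,2-trimethylcyclopentyl]-1,2-phenylene diacetate | Cc1cc([C@@]2(C)CCCC2(C)C)c(O)c(O)c1Cc1cc(OC(C)=O)c(OC(C)=O)c([C@@]2(C)CCCC2(C)C)c1
F4 | step 9 | methyl 3-[(S)-1,2,2-trimethylcyclopentyl]prop-2-ynoate | COC(=O)C#C[C@@]1(C)CCCC1(C)C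
F5 | step 9 | methyl 6-methoxy-4-methyl-2-[(S)-1,2,2-trimethylcyclopentyl]-6-(trimethylsilyloxy)cyclohexa-1,4-diene-1-carboxylate | COC(=O)C1=C([C@@]2(C)CCCC2(C)C)CC(C)=CC1(OC)O[Si](C)(C)C
F6 | step 9 | methyl 2-hydroxy-4-methyl-6-[(S)-1,2,2-trimethylcyclopentyl]benzoate | COC(=O)c1c(O)cc(C)cc1[C@@]2(C)CCCC2(C)C
F7 | step 9 | 2-(hydroxymethyl)-5-methyl-3-[(S)-1,2,2-trimethylcyclopentyl]phenol | OCc1c(O)cc(C)cc1[C@@]2(C)CCCC2(C)C
F8 | step 10 | 2-methoxy-4-methyl-6-[(S)-1,2,2-trimethylcyclopentyl]benzaldehyde | COc1cc(C)cc([C@@]2(C)CCCC2(C)C)c1C=O
F9 | step 10 | 2-methoxy-4-methyl-6-[(S)-1,2,2-trimethylcyclopentyl]phenyl formate | COc1cc(C)cc([C@@]2(C)CCCC2(C)C)c1OC=O
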